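- The unit for this flask is the turnover: one molecule of target made per molecule of enzyme charged.

the same everywhere: starting material 0.050 M; free enzyme 0.01 mol%
- east: second substrate 1 equiv; capture agent 1 mM; the very flask that is asked about, followed so far
- north-west: second substrate 1 equiv; capture agent 0.67 mM; run made earlier
- flask: second substrate 1.00 equiv; capture agent 1.00 mM; time 80 min

| run | time / min | target / % | starting material / % |
|---|---|---|---|
| east | 12.0 | 17.1 | 83.0 |
| east | 25.0 | 17.4 | 82.5 |
| east | 30.0 | 18.0 | 81.7 |
| east | 50.0 | 17.8 | 81.9 |
| east | 60.0 | 17.9 | 81.9 |
| east | 80.0 | 18.4 | 81.9 |
| north-west | 1.33 | 5.3 | 95.1 |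
| north-west | 2.00 | 7.6 | 93.1 |
| north-west | 3.00 | 9.8 | 90.1 |
| north-west | 5.00 | 13.7 | 85.2 |
| north-west | 6.00 | 16.4 | 84.6 |
| north-west | 10.0 | 20.2 | 79.5 |
| north-west | 15.0 | 23.7 | 76.7 |

(readings scatter by 0.3 percentage points)

- additions bring no volume worth counting
- the earlier runs were read with a standard deviation of 0.3 percentage points
- steps that have been proposed: capture agent + second complex -> trapped intermediate; starting material + free enzyme <-> first complex; second substrate + loaded enzyme <-> second complex; first complex -> loaded enzyme + first product; second complex -> free enzyme + target

- larch: at 80 min add free enzyme, 50.0% of the amount charged, then wait 2.5 h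
- alder: at 80 min take out 90% of the first product then present, then wait 2.5 h
- elm: at 80 min add second substrate, 100% of the amount charged, then wait 2.5 h
- ash: change nothing and wait 2.5 h more

1. target, in percent of the starting material first charged, at 80 min
2. the remedy with the largest gain of target, or "none" below 2 percentage points (larch / alder / elm / ash / none)
3. target present, in percent of the starting material first charged, after alder
4. target present, in percent of the starting material first charged, after ash

- In the east run, target and starting material stop moving while 81.9% of the starting material is still present: from 30.0 min to 80.0 min, target reads 18.0% to 18.4%, with a scatter of 0.3 percentage points.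
- The north-west run has the same charges but 0.67 mM of capture agent, and it reaches 23.7% by 15.0 min, more than the east plateau. So the stop moves with the capture agent, which points to the proposed trapping of second complex.
- Second complex can fall back to second substrate and loaded enzyme, which keeps the enzyme in its round, or it can release target or be trapped; what counts for the enzyme's working life is the split between release and trapping. The enzyme stands at 5.00 µM, and trapping it uses hardly any of the capture agent, so trapping runs pseudo-first-order at a steady split.
- A steady split gives each enzyme a fixed working life. The mean east plateau of 18.0% therefore gives a total turnover number N, target made per enzyme charged, of 1800.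
- In powers of ten, N has the logarithm 3.26 and the loading −4.00. Their sum, −0.744, is the logarithm of the plateau, which lies below the charge.
- The same split scaled to the north-west capture agent gives a plateau of 26.9%, above that run's last reading.
- My reckoning for this flask is 18.0% at 80 min. Waiting, alder and elm leave it there, since the plateau shows no working enzyme. Larch adds fresh turnovers worth 9 points, less than the starting material present.
- The forecast gives 18% (from 17.6% to 18.4%), chooses larch, and puts alder at 18% and ash at 18%. Its ground: “So the enzyme is being killed”.
- The flask gives 18.0%, with 18.0% after alder and 18.0% after ash. Trapped intermediate holds >99.9% of the catalyst at 80 min.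

    capture agent + second complex → trapped intermediate (k = 35.0 M⁻¹ s⁻¹)
    starting material + free enzyme ⇌ first complex (K = 15.0 M⁻¹, k = 310 M⁻¹ s⁻¹)
    second substrate + loaded enzyme ⇌ second complex (K = 27.0 M⁻¹, k = 5000 M⁻¹ s⁻¹)
    first complex → loaded enzyme + first product (k = 55.0 s⁻¹)
    second complex → free enzyme + target (k = 63.0 s⁻¹)

- Larch is the best remedy: N on the added enzyme gave 9 points, and the flask gains 9.1 points. In a neighbouring flask with 0.04 mol% of free enzyme, N gives 72.1%; that flask reaches 72.7% and still holds 27.3% of its starting material.

(The numbers in the tables were computed with constants of no real substance; noise was put on by code.)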